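**Strategy.** Everything rests on cutting the C3–C4 bond of ring C. The key step exploits that C3 carries the ester oxygen while C4 is a benzylic CH2 on ring A: the bond is therefore made as a C3=C4 enol ester double bond by ring-closing metathesis between a vinyl group on ring A and a 1-(aroyloxy)vinyl group at C3. The precursor is an open aryl ether that already holds the C2 stereocentre (from a copper-catalysed asymmetric propargylic etherification) and the 4-benzyloxybenzoate (from Markovnikov addition of the acid to the alkyne). One hydrogenation then sets C3 cis to the C2 aryl group and removes all five benzyl groups.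

Key step: step 6

Remarks: Flavan numbering is used (O1, C2, C3, C4, C4a, C5–C8, C8a; ring A = phloroglucinol ring, ring B = catechol ring, ring C = pyran ring). Assumption for step 3: the antipode of the Ph-pybox ligand is the one that delivers the (S)-ether 6; (R,R)-Ph-pybox is written, and its mirror image is to be used if a correlation run shows the opposite sense.

**Step 1**
Reactants: 1 3,5-bis(benzyloxy)phenol
Product: 2 2,4-bis(benzyloxy)-6-hydroxybenzaldehyde
Conditions: MgCl2, Et3N, (CH2O)n, MeCN, reflux; dilute aq. HCl work-up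
Reagents that add atoms: paraformaldehyde (as formaldehyde), C=O
Why: Magnesium-mediated ortho-formylation of a phenol (Casnati–Skattebøl): the magnesium phenoxide delivers formaldehyde only ortho to the phenol oxygen, the two ortho positions of 1 are equivalent, and a second equivalent of formaldehyde oxidises the hydroxymethyl stage to the aldehyde by hydride transfer.

**Step 2**
Reactants: 3 3,4-bis(benzyloxy)benzaldehyde
Product: 5 rac-1-[3,4-bis(benzyloxy)phenyl]prop-2-yn-1-yl acetate, via bromomagnesium propargylic alkoxide 4 (not isolated)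
Conditions: HC≡CMgBr, THF, 0 °C; then Ac2O, 0 °C to rt
Reagents that add atoms: ethynylmagnesium bromide, C#C[Mg]Br; acetic anhydride, CC(=O)OC(C)=O
Why: Grignard 1,2-addition of the acetylide to a non-enolisable aldehyde and O-acetylation of the magnesium alkoxide in the same flask; no stereocontrol is needed because step 3 is stereoconvergent.

**Step 3**
Reactants: 2 2,4-bis(benzyloxy)-6-hydroxybenzaldehyde; 5 rac-1-[3,4-bis(benzyloxy)phenyl]prop-2-yn-1-yl acetate
Product: 6 2,4-bis(benzyloxy)-6-{[(1S)-1-[3,4-bis(benzyloxy)phenyl]prop-2-yn-1-yl]oxy}benzaldehyde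
Conditions: CuOTf·½C6H6 (5 mol %), 2,6-bis[(4R)-4-phenyl-4,5-dihydrooxazol-2-yl]pyridine ((R,R)-Ph-pybox, 10 mol %), iPr2NEt, THF, −20 °C
Reagents that add atoms: none
Why: Copper-catalysed enantioselective propargylic etherification: both enantiomers of 5 converge on one copper allenylidene after loss of acetate from the copper acetylide, the phenoxide of 2 attacks its γ-carbon on the face left open by the pybox ligand and so sets the (S) centre that becomes C2, while the formyl group makes the phenol acidic and keeps ring A from competing C-propargylation.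

**Step 4**
Reactants: 6 2,4-bis(benzyloxy)-6-{[(1S)-1-[3,4-bis(benzyloxy)phenyl]prop-2-yn-1-yl]oxy}benzaldehyde
Product: 7 1,5-bis(benzyloxy)-3-{[(1S)-1-[3,4-bis(benzyloxy)phenyl]prop-2-yn-1-yl]oxy}-2-ethenylbenzene
Conditions: Ph3PCH3Br, NaN(SiMe3)2, THF, −78 to 0 °C
Reagents that add atoms: methyltriphenylphosphonium bromide, C[P+](c1ccccc1)(c1ccccc1)c1ccccc1.[Br-]
Why: Wittig methylenation of a non-enolisable aromatic aldehyde; the ylide is far too weak a base to remove the propargylic C–H or the alkyne C–H, so the (S) centre and the propargyl ether are untouched.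

**Step 5**
Reactants: 7 1,5-bis(benzyloxy)-3-{[(1S)-1-[3,4-bis(benzyloxy)phenyl]prop-2-yn-1-yl]oxy}-2-ethenylbenzene; 8 4-(benzyloxy)benzoic acid
Product: 9 (3R)-3-[3,4-bis(benzyloxy)phenyl]-3-[3,5-bis(benzyloxy)-2-ethenylphenoxy]prop-1-en-2-yl 4-(benzyloxy)benzoate
Conditions: [RuCl2(p-cymene)]2 (2 mol %), P(2-furyl)3, Na2CO3 (cat.), toluene, 50 °C
Reagents that add atoms: none
Why: Ruthenium-catalysed Markovnikov hydro-oxycarbonylation of a terminal alkyne (π-activation and carboxylate attack at the internal carbon) installs the ester of the target on the future C3 as a 1,1-disubstituted enol ester under nearly neutral conditions; the stereocentre is not involved and its descriptor changes from S to R only through the priority rules.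

**Step 6**
Reactants: 9 (3R)-3-[3,4-bis(benzyloxy)phenyl]-3-[3,5-bis(benzyloxy)-2-ethenylphenoxy]prop-1-en-2-yl 4-(benzyloxy)benzoate
Product: 10 (2R)-5,7-bis(benzyloxy)-2-[3,4-bis(benzyloxy)phenyl]-2H-chromen-3-yl 4-(benzyloxy)benzoate
Conditions: second-generation Hoveyda–Grubbs catalyst RuCl2(SIMes)(=CH–C6H4-2-OiPr) (5–10 mol %), 1,4-benzoquinone (10 mol %), toluene (0.005 M), 60 °C, dark
Reagents that add atoms: none
Why: Ring-closing olefin metathesis: the ruthenium alkylidene loads on the vinyl group of ring A (the future C4), adds intramolecularly by [2+2] to the 1,1-disubstituted enol ester olefin (the future C3) and cycloreverts, so that the C3=C4 bond is formed and ethylene is lost. The closest known reactions are the ring-closing metathesis of 2-vinylaryl allyl ethers to 2H-chromenes and the enol ether–ene and silyl enol ether–ene ring-closing metatheses that give cyclic enol derivatives. Ring C (O1, C2, C3, C4, C4a, C8a) is closed as a six-membered ring with the new double bond endocyclic, the O1–C2 ether acting as the tether. No stereocentre is created: the (R) centre at C2 is carried through and C3 is set afterwards, in step 7, under its control. The step needs ring closure to win over cross-metathesis, double-bond migration and racemisation: high dilution and the six-membered ring favour closure, initiation on the styrene keeps the catalyst off the hindered enol ester terminus, benzoquinone suppresses ruthenium hydride migration of the C3=CH2 bond towards C2, and exclusion of light with a bath of at most 60 °C avoids electrocyclic opening of the 2H-chromene.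

**Step 7**
Reactants: 10 (2R)-5,7-bis(benzyloxy)-2-[3,4-bis(benzyloxy)phenyl]-2H-chromen-3-yl 4-(benzyloxy)benzoate
Product: 11 (2R,3R)-2-(3,4-dihydroxyphenyl)-5,7-dihydroxy-3,4-dihydro-2H-chromen-3-yl 4-hydroxybenzoate (epicatechin 3-O-p-hydroxybenzoate)
Conditions: H2 (1 atm), Pd(OH)2/C, THF–MeOH, rt
Reagents that add atoms: none
Why: Heterogeneous hydrogenation with hydrogenolysis: allylic 1,2-strain with the C3 ester holds the C2 aryl group pseudo-axial so that it shields one face of the C3=C4 enol ester, hydrogen is therefore delivered syn to the opposite face and places the ester cis to the aryl group (3R), and the same catalyst cleaves the five benzyl ethers, the conjugated alkene being expected to be saturated before the cyclic C2–O1 bond can be cleaved.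

**Compound list**
1 | 3,5-bis(benzyloxy)phenol | Oc1cc(OCc2ccccc2)cc(OCc2ccccc2)c1 | starting material
2 | 2,4-bis(benzyloxy)-6-hydroxybenzaldehyde | O=Cc1c(O)cc(OCc2ccccc2)cc1OCc1ccccc1 | intermediate
3 | 3,4-bis(benzyloxy)benzaldehyde | O=Cc1ccc(OCc2ccccc2)c(OCc2ccccc2)c1 | starting material
4 | bromomagnesium 1-[3,4-bis(benzyloxy)phenyl]prop-2-yn-1-olate (racemic) | C#CC(O[Mg]Br)c1ccc(OCc2ccccc2)c(OCc2ccccc2)c1 | intermediate
5 | rac-1-[3,4-bis(benzyloxy)phenyl]prop-2-yn-1-yl acetate | C#CC(OC(C)=O)c1ccc(OCc2ccccc2)c(OCc2ccccc2)c1 | intermediate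
6 | 2,4-bis(benzyloxy)-6-{[(1S)-1-[3,4-bis(benzyloxy)phenyl]prop-2-yn-1-yl]oxy}benzaldehyde | O=Cc1c(OCc2ccccc2)cc(OCc2ccccc2)cc1O[C@@H](C#C)c1ccc(OCc2ccccc2)c(OCc2ccccc2)c1 | intermediate
7 | 1,5-bis(benzyloxy)-3-{[(1S)-1-[3,4-bis(benzyloxy)phenyl]prop-2-yn-1-yl]oxy}-2-ethenylbenzene | C=Cc1c(OCc2ccccc2)cc(OCc2ccccc2)cc1O[C@@H](C#C)c1ccc(OCc2ccccc2)c(OCc2ccccc2)c1 | intermediate
8 | 4-(benzyloxy)benzoic acid | OC(=O)c1ccc(OCc2ccccc2)cc1 | starting material
9 | (3R)-3-[3,4-bis(benzyloxy)phenyl]-3-[3,5-bis(benzyloxy)-2-ethenylphenoxy]prop-1-en-2-yl 4-(benzyloxy)benzoate | C=Cc1c(OCc2ccccc2)cc(OCc2ccccc2)cc1O[C@@H](C(=C)OC(=O)c1ccc(OCc2ccccc2)cc1)c1ccc(OCc2ccccc2)c(OCc2ccccc2)c1 | intermediate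
10 | (2R)-5,7-bis(benzyloxy)-2-[3,4-bis(benzyloxy)phenyl]-2H-chromen-3-yl 4-(benzyloxy)benzoate | O=C(OC1=Cc2c(OCc3ccccc3)cc(OCc3ccccc3)cc2O[C@@H]1c1ccc(OCc2ccccc2)c(OCc2ccccc2)c1)c1ccc(OCc2ccccc2)cc1 | intermediate
11 | (2R,3R)-2-(3,4-dihydroxyphenyl)-5,7-dihydroxy-3,4-dihydro-2H-chromen-3-yl 4-hydroxybenzoate | O=C(O[C@@H]1Cc2c(O)cc(O)cc2O[C@@H]1c1ccc(O)c(O)c1)c1ccc(O)cc1 | target

**Total step count:** 7. **Longest linear sequence:** 6 steps (steps 1, 3, 4, 5, 6, 7; the branch through step 2 is equally long).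

**Steps most likely to fail**

Step 6. The hindered 1,1-disubstituted enol ester olefin may fail to enter the metallacycle, so that the catalyst decays or the styrene ends dimerise, or the C3=CH2 bond may migrate towards C2 with loss of the C2 configuration. The fallback introduces the C3 oxygen after ring closure and sets out from 7. Semi-hydrogenation (H2, Pd/CaCO3 poisoned with Pb(OAc)2, quinoline, EtOAc) should give 1,5-bis(benzyloxy)-3-{[(1S)-1-[3,4-bis(benzyloxy)phenyl]prop-2-en-1-yl]oxy}-2-ethenylbenzene F1. The well-established ring-closing metathesis of such vinylaryl allyl ethers (second-generation Grubbs catalyst, CH2Cl2, 40 °C) closes the same C3–C4 bond to (2S)-5,7-bis(benzyloxy)-2-[3,4-bis(benzyloxy)phenyl]-2H-chromene F2. Hydroboration–oxidation (BH3·THF, then NaOH/H2O2) anti to the aryl group should give the 2,3-trans alcohol (2R,3S)-5,7-bis(benzyloxy)-2-[3,4-bis(benzyloxy)phenyl]chroman-3-ol F3. Dess–Martin periodinane gives (2R)-5,7-bis(benzyloxy)-2-[3,4-bis(benzyloxy)phenyl]chroman-3-one F4, and LiBH(s-Bu)3 at −78 °C, attacking anti to the aryl group, should give the cis alcohol (2R,3R)-5,7-bis(benzyloxy)-2-[3,4-bis(benzyloxy)phenyl]chroman-3-ol F5. Esterification with 8 (EDC·HCl, DMAP, CH2Cl2) gives (2R,3R)-5,7-bis(benzyloxy)-2-[3,4-bis(benzyloxy)phenyl]chroman-3-yl 4-(benzyloxy)benzoate F6, and hydrogenolysis (H2, Pd(OH)2/C) comes back to the route at 11.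

Step 5. The carboxylate may add at the terminal carbon (vinylidene pathway) or not at all to the α-branched alkyne. The fallback sets out from 7 and builds the enol ester by borylation and oxidative C–O coupling. Copper-catalysed α-selective protoboration ((SIMes)CuCl, NaOtBu cat., B2pin2 (1 equiv), MeOH, THF, low temperature to spare the styrene) should give 2-{(3S)-3-[3,4-bis(benzyloxy)phenyl]-3-[3,5-bis(benzyloxy)-2-ethenylphenoxy]prop-1-en-2-yl}-4,4,5,5-tetramethyl-1,3,2-dioxaborolane F7. KHF2 in aqueous MeOH converts it into potassium {(3S)-3-[3,4-bis(benzyloxy)phenyl]-3-[3,5-bis(benzyloxy)-2-ethenylphenoxy]prop-1-en-2-yl}trifluoroborate F8. Copper-mediated oxidative coupling of this alkenyltrifluoroborate with acid 8 (Cu(OAc)2, DMAP, 4 Å molecular sieves, O2, CH2Cl2) comes back to the route at 9.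

Step 3. The enantiomeric purity may be eroded by re-ionisation of the product ether, ring A may be propargylated on carbon, or the sense of induction may be the wrong one. The fallback makes the C2–O1 bond by inversion of a preformed carbinol and sets out from 3. Addition of HC≡CMgBr (THF, 0 °C, aqueous work-up) gives rac-1-[3,4-bis(benzyloxy)phenyl]prop-2-yn-1-ol F9, and MnO2 (CH2Cl2) gives 1-[3,4-bis(benzyloxy)phenyl]prop-2-yn-1-one F10. Oxazaborolidine-catalysed borane reduction (CBS catalyst antipode chosen for the R carbinol, BH3·SMe2, THF, −30 °C) gives (1R)-1-[3,4-bis(benzyloxy)phenyl]prop-2-yn-1-ol F11. Mitsunobu etherification with the acidic phenol 2 (PPh3, DIAD, toluene, −20 °C) proceeds with inversion and comes back to the route at 6.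

**Further compounds**
F1 | step 6 | 1,5-bis(benzyloxy)-3-{[(1S)-1-[3,4-bis(benzyloxy)phenyl]prop-2-en-1-yl]oxy}-2-ethenylbenzene | C=Cc1c(OCc2ccccc2)cc(OCc2ccccc2)cc1O[C@@H](C=C)c1ccc(OCc2ccccc2)c(OCc2ccccc2)c1
F2 | step 6 | (2S)-5,7-bis(benzyloxy)-2-[3,4-bis(benzyloxy)phenyl]-2H-chromene | C1=Cc2c(OCc3ccccc3)cc(OCc3ccccc3)cc2O[C@@H]1c1ccc(OCc2ccccc2)c(OCc2ccccc2)c1
F3 | step 6 | (2R,3S)-5,7-bis(benzyloxy)-2-[3,4-bis(benzyloxy)phenyl]chroman-3-ol | O[C@H]1Cc2c(OCc3ccccc3)cc(OCc3ccccc3)cc2O[C@@H]1c1ccc(OCc2ccccc2)c(OCc2ccccc2)c1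
F4 | step 6 | (2R)-5,7-bis(benzyloxy)-2-[3,4-bis(benzyloxy)phenyl]chroman-3-one | O=C1Cc2c(OCc3ccccc3)cc(OCc3ccccc3)cc2O[C@@H]1c1ccc(OCc2ccccc2)c(OCc2ccccc2)c1
F5 | step 6 | (2R,3R)-5,7-bis(benzyloxy)-2-[3,4-bis(benzyloxy)phenyl]chroman-3-ol | O[C@@H]1Cc2c(OCc3ccccc3)cc(OCc3ccccc3)cc2O[C@@H]1c1ccc(OCc2ccccc2)c(OCc2ccccc2)c1
F6 | step 6 | (2R,3R)-5,7-bis(benzyloxy)-2-[3,4-bis(benzyloxy)phenyl]chroman-3-yl 4-(benzyloxy)benzoate | O=C(O[C@@H]1Cc2c(OCc3ccccc3)cc(OCc3ccccc3)cc2O[C@@H]1c1ccc(OCc2ccccc2)c(OCc2ccccc2)c1)c1ccc(OCc2ccccc2)cc1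
F7 | step 5 | 2-{(3S)-3-[3,4-bis(benzyloxy)phenyl]-3-[3,5-bis(benzyloxy)-2-ethenylphenoxy]prop-1-en-2-yl}-4,4,5,5-tetramethyl-1,3,2-dioxaborolane | C=Cc1c(OCc2ccccc2)cc(OCc2ccccc2)cc1O[C@@H](C(=C)B1OC(C)(C)C(C)(C)O1)c1ccc(OCc2ccccc2)c(OCc2ccccc2)c1
F8 | step 5 | potassium {(3S)-3-[3,4-bis(benzyloxy)phenyl]-3-[3,5-bis(benzyloxy)-2-ethenylphenoxy]prop-1-en-2-yl}trifluoroborate | C=Cc1c(OCc2ccccc2)cc(OCc2ccccc2)cc1O[C@@H](C(=C)[B-](F)(F)F)c1ccc(OCc2ccccc2)c(OCc2ccccc2)c1.[K+]
F9 | step 3 | rac-1-[3,4-bis(benzyloxy)phenyl]prop-2-yn-1-ol | C#CC(O)c1ccc(OCc2ccccc2)c(OCc2ccccc2)c1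
F10 | step 3 | 1-[3,4-bis(benzyloxy)phenyl]prop-2-yn-1-one | C#CC(=O)c1ccc(OCc2ccccc2)c(OCc2ccccc2)c1
F11 | step 3 | (1R)-1-[3,4-bis(benzyloxy)phenyl]prop-2-yn-1-ol | C#C[C@@H](O)c1ccc(OCc2ccccc2)c(OCc2ccccc2)c1
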